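Equilibrium cannot be what halts these runs: mirror-image products would then stand level, yet the west run holds left-handed product at 7.58% against right-handed product at 3.50%, flat from the first reading.

| flask | left-handed substrate | right-handed substrate | partner | free catalyst | remark | time |
|---|---|---|---|---|---|---|
| south-west | 1 M | 1 M | 0.84 M | 5 mM | run made earlier |  |
| north | 1 M | 1 M | 1.3 M | 5 mM | run made earlier |  |
| west | 1 M | 1 M | 0.60 M | 2.5 mM | run made earlier |  |
| flask | 1.0 M | 1.0 M | 0.600 M | 5.0 mM |  | 8.0 h |

| run | time / h | left-handed product / % | right-handed product / % |
|---|---|---|---|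
| south-west | 1.33 | 15.2 | 7.3 |
| south-west | 2.50 | 14.8 | 7.4 |
| south-west | 4.00 | 14.3 | 7.3 |
| south-west | 5.00 | 14.5 | 7.3 |
| south-west | 6.00 | 14.7 | 7.7 |
| north | 0.500 | 19.9 | 11.6 |
| north | 1.00 | 19.0 | 11.7 |
| north | 2.00 | 19.4 | 11.7 |
| north | 3.00 | 18.6 | 11.6 |
| north | 6.00 | 19.0 | 11.5 |
| west | 0.500 | 7.7 | 3.7 |
| west | 1.50 | 7.4 | 3.4 |
| west | 3.00 | 7.5 | 3.6 |
| west | 5.00 | 7.7 | 3.1 |
| west | 6.00 | 7.6 | 3.7 |

(each reading ± 0.3 percentage points)

- free catalyst is single-handed; left-handed substrate and right-handed substrate are mirror images of each other, charged as a racemate, each of them at the stated concentration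
- an excess is the difference of the two amounts in percent of their sum
- an excess is below zero if the other one leads

- excess of left-handed product over right-handed product in the product at 50 min
- excess of left-handed product over right-handed product in the product at 8.0 h
- part of the left-handed substrate and right-handed substrate charged together that has reacted at 8.0 h

Two of us read this differently. The forecaster holds that the catalyst is dying or the reaction otherwise stalling, and takes “the final extent as catalyst dose”, scaled by partner. The forecast is 35% at 50 min, 34% at 8.0 h and 18% reacted.

I hold that the partner is the clock. Picture a tank with two drains, the catalysed step and some loss elsewhere, each proportional to the level, so the share through each drain follows the catalyst and not the level. The west run made 0.222 M of product; I take its 0.60 M of partner as gone by the plateau, one partner per product. The split x, partner turned to product over partner lost elsewhere, then reads 0.586. Dividing by the 2.5 mM of catalyst gives g = 0.234 mM⁻¹, the split per unit of catalyst charged.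

The flask has the west run's partner and twice its catalyst, so x = 1.17. My reckoning is 16.2% reacted, with the excess the west run reads, 36.8%.

Against my view stand the runs at 5 mM of catalyst: x reads 1.11 in the south-west run but less in the north run, 0.901, with more partner.

The flask gives 16.7% reacted, against 16.2% from g, with an excess of 38.6% at 50 min and 38.6% at 8.0 h.

partner → decomposed reagent (k = 0.00120 s⁻¹); free catalyst + left-handed substrate ⇌ catalyst intermediate A (K = 0.510 M⁻¹, k = 0.500 M⁻¹ s⁻¹); free catalyst + right-handed substrate ⇌ catalyst intermediate B (K = 0.420 M⁻¹, k = 18.0 M⁻¹ s⁻¹); partner + catalyst intermediate B → free catalyst + right-handed product (k = 0.560 M⁻¹ s⁻¹); free catalyst → spent catalyst (k = 0.00170 s⁻¹); partner + catalyst intermediate A → free catalyst + left-handed product (k = 1.70 M⁻¹ s⁻¹) At 0.800 h the flask holds 0.357% of its partner, with 94.0% of the catalyst spent; at 8.00 h it holds less of its partner, the limiting reagent, at 0% of the charge, than of its left-handed substrate, at 77%. The forecaster's rule keeps its ground on one neighbour: carried by its own power 0.7 to the flask with 1.5 M of partner, 18% becomes 34.2%, and that neighbour gives 34.7%. With 0.013 M of catalyst, g gives x = 3.05, hence 22.6% reacted, and that neighbour gives 23.7%.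

The runs are calculated from invented constants; the scatter is artificial.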